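Compound numbers are those of the compound list after the steps. C1–C6 denote the carbons of the central benzene ring (ring A).

## Analysis of the target

Selaginellin is a single benzene ring (ring A) with four contiguous substituents. C1 carries the exocyclic carbon of a quinone methide, which also bears a 4-hydroxyphenyl ring and is part of a cyclohexa-2,5-dienone. C2 carries a 4-hydroxyphenyl ring, C5 a hydroxymethyl group and C6 a (4-hydroxyphenyl)ethynyl group; C3 and C4 are CH. There is no stereocentre, and the dienone and phenol rings on the exocyclic carbon are exchanged by proton tautomerism, so no double-bond geometry has to be set. The quinone methide is an electrophile and is simply the dehydrated form of a bis(4-hydroxyphenyl)carbinol, so it should be unveiled last. The derived triaryl cation can close onto the C2 aryl ring to a fluorene under strong acid, and the C6 alkyne lies ortho to a benzylic alcohol that can add to it under strong base or π-acid catalysis. The difficulty is the crowding along C2–C1–C6–C5 and the need to tell apart C1 and C6, both of which are best derived from carbonyl carbons. The strategy rests on three features of ring A: the unsubstituted C3–C4 edge can carry a removable Si–O–Si bridge; C1 and C6 can both arrive as aroyl-bearing carbons of one symmetric alkyne; and the C5 hydroxymethyl group is adjacent to C6 only, so it can mask the C6 carbonyl selectively.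

## Retrosynthetic reasoning

**23 from 22.** The quinone methide is cut back to the triaryl carbinol at the C1 substituent. All four phenolic oxygens carry the same acid-labile methoxymethyl acetal and the primary alcohol a silyl ether, so one acid treatment should remove everything and ionise the carbinol. Methyl ethers were not kept, because Lewis-acid demethylation would endanger the benzylic alcohol and the alkyne.

**22 from 21.** The C6–C≡C–aryl unit is traced to the C6 aryl ketone. The alkyne carbon that is inserted comes from a one-carbon diazo carbanion (Colvin homologation with 1,2-aryl shift). This makes C6 a carbonyl carbon like C1, which is what allows both to come from one symmetric alkyne. The forward reaction has to reach a crowded diaryl ketone.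

**21 from 20, and 20 from 16 and 19.** The bond between the carbinol carbon on C1 and one of its two aryl rings is cut, giving aryllithium 19 (from bromide 18, from 17) and a C1 ketone. In 16 the C5 hydroxymethyl group has closed onto the C6 carbonyl as a five-membered hemiketal, so C1 is the only free ketone. Silylation of the primary hydroxyl in 20 then reopens the C6 ketone in 21.

**16 from 14.** The C3–H and C4–H bonds are traced to the two aryl–silicon bonds of the bridge. Fluoride cleaves both and also the silyl ether on the C5 oxygen, so hydroxy diketone 15 forms and closes to 16 in one operation.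

**14 from 9 and 13.** Ring A is cut at C1–C2, C3–C4 and C5–C6. This leaves diyne 9, whose two silicon-bound alkyne carbons become C3 and C4, and the symmetric ynedione 13, whose alkyne carbons become C1 and C6. The cut is made here because one catalytic step then delivers the fully substituted ring with the C2 aryl, the C5 oxymethyl and both aroyl groups in place. The forward reaction has to favour the crossed cycloaddition over self-trimerisation.

**9 from 6 and 7, and 6 from 3 and 4.** The two Si–C(sp) bonds are cut. The preformed Si–O–Si unit of 4 is substituted twice in sequence by two lithium acetylides (5, then 8), which avoids a statistical cross-condensation of two silanols.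

**13 from 12, 12 from 2 and 10, 3 from 2, 2 from 1.** The ynedione comes from oxidation of the diol obtained from acetylene and two molecules of aldehyde 2. The same aldehyde gives alkyne 3 by one-carbon homologation, so 1 supplies three of the four oxygenated aryl rings.

## Alternatives that were turned down

**Alternative 1:** The disconnection is the C6 alkyne alone. Alkyne carbinol A1 would come from ketone A2 by addition of a lithiated silyldiazomethane to the C6 carbonyl, loss of silanolate and nitrogen, and 1,2-aryl shift of the alkylidene carbene.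
- For it: the alkyne is installed without a halide or triflate at the most crowded position, and the aryl shift is a dependable way to a diarylalkyne. On this point it is exactly as strong as the chosen route, which uses the same transformation in step 12 on 21.
- Against it: as a strategy it leaves open how the four contiguous substituents of A2 are assembled. A2 would have to be built by successive acylations and couplings on a preformed benzene, each at a doubly ortho-substituted position.
- Comparison: the chosen strategy keeps this homologation as a finishing step but puts the strategic weight on a step that creates ring A and both carbonyl-bearing carbons at once.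

**Alternative 2:** Ring A is cut at C1–C2 and C4–C5 and taken down to a cyclohexenone. Under a diarylprolinol silyl ether, diketone A4 would add through its central carbon to enal A5, and the α′-carbon of the alkyl ketone would condense with the aldehyde to give cyclohexenone A3.
- For it: cheap acyclic materials, no transition metal in the ring-forming step, and regiochemistry fixed by the polarity of the Michael and aldol steps. There is only one aryl ketone, so no carbonyl differentiation is needed, and the ring oxygen at C6 would allow the arylethynyl group to enter by cross-coupling. On both of these points it is stronger than the chosen route.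
- Against it: the catalyst sets two stereocentres in A3 that aromatisation destroys. The ring must still be dehydrogenated, the C6 oxygen activated and coupled at a doubly flanked position, and the benzyl ether removed without touching the alkyne. 1,3-Diketones also tend to close through oxygen onto the enal carbonyl to give dihydropyranols instead of carbocycles.
- Comparison: the chosen strategy reaches the aromatic oxidation level directly and needs no redox adjustment of the ring. It pays for this with the ketone differentiation in step 10.

**Alternative 3:** Ring A is kept and the C6–CH2 and C1–C(=O) bonds are made by aryne insertion. Fluoride would convert silyl triflate A7 into the C1≡C6 aryne; the enolate carbon of diketone A8 adds at C6, the aryl anion at C1 attacks the neighbouring ketone, and the four-membered alkoxide fragments to give A6.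
- For it: two adjacent carbon substituents are installed in one step. The two carbonyl groups of A6 are intrinsically different (one enolisable, one not), so an aryllithium can be directed to C1 and the other ketone converted into the alkyne by enol sulfonate elimination. Both operations are more secure than steps 10 and 12 of the chosen route.
- Against it: the direction of attack on the aryne depends on the chlorine at C2 overriding the oxymethyl group at C5, which hinders C6 and weakly directs the other way. A7 is itself a contiguously tetrasubstituted benzene that needs a multistep synthesis. The C2 aryl ring must be introduced late by coupling of a hindered aryl chloride.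
- Comparison: in the chosen strategy the regiochemistry follows from the tether and the symmetry of 13, not from aryne distortion, and the C2 aryl ring is present from the start.

Key step: step 7

## Route

Assumption: 16, 20 and 21 are ring–chain tautomers of hydroxy ketones. 16 and 20 are written as the hemiketal closed by the C5 oxygen and 21 as the open ketone; all forms of one compound should converge on the same product in the next step.

Step 1
Reactants: 1 4-hydroxybenzaldehyde
Product: 2 4-(methoxymethoxy)benzaldehyde
Conditions: MOMCl, i-Pr2NEt, CH2Cl2, 0 °C to rt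
Reagents that add atoms: chloromethyl methyl ether, COCCl
Why: O-alkylation of the phenoxide by the reactive α-chloro ether (Williamson-type acetal formation); the aldehyde is inert under these conditions.

Step 2
Reactants: 2 4-(methoxymethoxy)benzaldehyde
Product: 3 1-ethynyl-4-(methoxymethoxy)benzene
Conditions: dimethyl (1-diazo-2-oxopropyl)phosphonate, K2CO3, MeOH, 0 °C to rt
Reagents that add atoms: dimethyl (1-diazo-2-oxopropyl)phosphonate, CC(=O)C(=[N+]=[N-])P(=O)(OC)OC
Why: Ohira–Bestmann variant of the Seyferth–Gilbert homologation; methanolysis frees the diazomethylphosphonate anion, which adds to the aldehyde, and loss of phosphate and nitrogen with 1,2-hydride shift gives the terminal alkyne. The aryl acetal is stable to carbonate in methanol.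

Step 3
Reactants: 3 1-ethynyl-4-(methoxymethoxy)benzene; 4 1,3-dichloro-1,1,3,3-tetramethyldisiloxane (3 equiv)
Product: 6 1-chloro-3-{[4-(methoxymethoxy)phenyl]ethynyl}-1,1,3,3-tetramethyldisiloxane, via lithium [4-(methoxymethoxy)phenyl]acetylide 5 (not isolated)
Conditions: n-BuLi, THF, −78 °C; added by cannula to 4 (3 equiv), THF, −78 °C to rt; excess 4 removed in vacuo, crude 6 used directly
Reagents that add atoms: none
Why: Nucleophilic substitution at silicon by a lithium acetylide; inverse addition to an excess of the dichloride should hold the reaction at mono-substitution, and the volatile excess is distilled off.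

Step 4
Reactants: 7 tert-butyldimethyl(prop-2-yn-1-yloxy)silane; 6 1-chloro-3-{[4-(methoxymethoxy)phenyl]ethynyl}-1,1,3,3-tetramethyldisiloxane
Product: 9 1-{3-[(tert-butyldimethylsilyl)oxy]prop-1-yn-1-yl}-3-{[4-(methoxymethoxy)phenyl]ethynyl}-1,1,3,3-tetramethyldisiloxane, via lithium 3-[(tert-butyldimethylsilyl)oxy]prop-1-yn-1-ide 8 (not isolated)
Conditions: n-BuLi, THF, −78 °C; then 6, −78 °C to rt; neutral aqueous work-up
Reagents that add atoms: none
Why: Second acetylide substitution at the remaining Si–Cl bond, which is far more electrophilic than the Si–O–Si or Si–C(sp) bonds; the unsymmetrical diyne should be stable to neutral work-up and chromatography.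

Step 5
Reactants: 10 acetylene; 2 4-(methoxymethoxy)benzaldehyde (2 equiv)
Product: 12 1,4-bis[4-(methoxymethoxy)phenyl]but-2-yne-1,4-diol (mixture of meso and racemic diastereomers), via ethynylenedimagnesium dibromide 11 (not isolated)
Conditions: EtMgBr (2 equiv), THF, 0 to 50 °C; then 2, 0 °C to rt; aq NH4Cl
Reagents that add atoms: none
Why: Double deprotonation of acetylene gives the bis-Grignard reagent, which adds twice to the aldehyde; the diastereomer mixture is irrelevant because both carbinol centres are oxidised next.

Step 6
Reactants: 12 1,4-bis[4-(methoxymethoxy)phenyl]but-2-yne-1,4-diol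
Product: 13 1,4-bis[4-(methoxymethoxy)phenyl]but-2-yne-1,4-dione
Conditions: MnO2 (activated, excess), CH2Cl2, rt
Reagents that add atoms: none
Why: MnO2 oxidises alcohols that are both benzylic and propargylic under neutral conditions, which suits the electrophilic ynedione product and the acetals.

Step 7
Reactants: 9 1-{3-[(tert-butyldimethylsilyl)oxy]prop-1-yn-1-yl}-3-{[4-(methoxymethoxy)phenyl]ethynyl}-1,1,3,3-tetramethyldisiloxane; 13 1,4-bis[4-(methoxymethoxy)phenyl]but-2-yne-1,4-dione (1.5 equiv)
Product: 14 {7-({[tert-butyl(dimethyl)silyl]oxy}methyl)-4-[4-(methoxymethoxy)phenyl]-1,1,3,3-tetramethyl-1,3-dihydro-2,1,3-benzoxadisilole-5,6-diyl}bis{[4-(methoxymethoxy)phenyl]methanone}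
Conditions: RhCl(PPh3)3 (10 mol %), toluene, 100 °C, slow addition of 9 to 13 and catalyst
Reagents that add atoms: none
Why: After loss of one PPh3, monovalent rhodium binds the two silicon-bound alkynes of 9 and couples them oxidatively to a rhodacyclopentadiene of trivalent rhodium; this forms the C3–C4 bond and closes the five-membered C–Si–O–Si–C ring by joining the two inner alkyne carbons that the three-atom tether holds next to each other. Ynedione 13, the better π-acceptor, then coordinates and inserts, and reductive elimination forms C1–C2 and C5–C6, closes ring A as the six-membered arene and returns monovalent rhodium. The closest known reaction type is the rhodium- or cobalt-catalysed [2+2+2] cycloaddition of silicon-tethered 1,6-diynes with electron-poor alkynes. No stereocentre is formed. The step needs chemoselectivity for the crossed adduct over self-trimerisation of 9 or 13: the silylated, fully substituted termini of 9 make a second molecule of 9 a poor third partner, 13 is held in excess and 9 is added slowly. Regiochemistry is not in question, because the tether forces C3 next to C4 and 13 is symmetric, so the aroyl carbons must arrive at C1 and C6 with the aryl ring at C2 and the silyloxymethyl group at C5.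

Step 8
Reactants: 14 {7-({[tert-butyl(dimethyl)silyl]oxy}methyl)-4-[4-(methoxymethoxy)phenyl]-1,1,3,3-tetramethyl-1,3-dihydro-2,1,3-benzoxadisilole-5,6-diyl}bis{[4-(methoxymethoxy)phenyl]methanone}
Product: 16 7-[4-(methoxymethoxy)benzoyl]-1,6-bis[4-(methoxymethoxy)phenyl]-1,3-dihydro-2-benzofuran-1-ol (racemic), via open-chain hydroxy diketone 15 (not isolated)
Conditions: Bu4NF·3H2O (6 equiv), THF, 60 °C; aq NH4Cl
Reagents that add atoms: none
Why: Fluoride-promoted protodesilylation of the two aryl–silicon bonds through pentacoordinate siliconates, helped by the electron-poor ring and the Si–O substituent, with water as proton source; the same reagent cleaves the silyl ether. The freed C5 hydroxymethyl group should add to the adjacent C6 carbonyl (5-exo-trig hemiketalisation); it cannot reach the C1 carbonyl, so only C6 is masked. The diaryl ketones have no α-hydrogen and the aryl acetals are inert to fluoride.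

Step 9
Reactants: 17 4-bromophenol
Product: 18 1-bromo-4-(methoxymethoxy)benzene
Conditions: MOMCl, i-Pr2NEt, CH2Cl2, 0 °C to rt
Reagents that add atoms: chloromethyl methyl ether, COCCl
Why: Phenol O-alkylation as in step 1.

Step 10
Reactants: 18 1-bromo-4-(methoxymethoxy)benzene (2.3 equiv); 16 7-[4-(methoxymethoxy)benzoyl]-1,6-bis[4-(methoxymethoxy)phenyl]-1,3-dihydro-2-benzofuran-1-ol
Product: 20 7-{hydroxybis[4-(methoxymethoxy)phenyl]methyl}-1,6-bis[4-(methoxymethoxy)phenyl]-1,3-dihydro-2-benzofuran-1-ol (racemic), via [4-(methoxymethoxy)phenyl]lithium 19 (not isolated)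
Conditions: n-BuLi, THF, −78 °C; then 16 in THF, −78 to −40 °C; aq NH4Cl
Reagents that add atoms: none
Why: Bromine–lithium exchange, then 1,2-addition of the aryllithium to a diaryl ketone. The first equivalent deprotonates the hemiketal, and the lithium hemiketalate (the same species as the tetrahedral adduct of an aryllithium with a phthalide, which persists in the cold) keeps C6 masked, so C1 is the only free carbonyl. After addition at C1 the new tertiary alkoxide can also close onto C6, which guards against a second addition.

Step 11
Reactants: 20 7-{hydroxybis[4-(methoxymethoxy)phenyl]methyl}-1,6-bis[4-(methoxymethoxy)phenyl]-1,3-dihydro-2-benzofuran-1-ol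
Product: 21 {6-({[tert-butyl(dimethyl)silyl]oxy}methyl)-2-{hydroxybis[4-(methoxymethoxy)phenyl]methyl}-3-[4-(methoxymethoxy)phenyl]phenyl}[4-(methoxymethoxy)phenyl]methanone
Conditions: TBSCl, imidazole, DMF, 0 °C to rt
Reagents that add atoms: tert-butyldimethylsilyl chloride, CC(C)(C)[Si](C)(C)Cl
Why: Selective silylation of the primary hydroxyl of the open tautomer; the tertiary hydroxyls are too hindered for this reagent. Trapping the primary oxygen removes the hemiketal that used it and returns C6 to the ketone level.

Step 12
Reactants: 21 {6-({[tert-butyl(dimethyl)silyl]oxy}methyl)-2-{hydroxybis[4-(methoxymethoxy)phenyl]methyl}-3-[4-(methoxymethoxy)phenyl]phenyl}[4-(methoxymethoxy)phenyl]methanone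
Product: 22 {3-({[tert-butyl(dimethyl)silyl]oxy}methyl)-2-{[4-(methoxymethoxy)phenyl]ethynyl}-6-[4-(methoxymethoxy)phenyl]phenyl}bis[4-(methoxymethoxy)phenyl]methanol
Conditions: Me3SiCHN2 (3 equiv), n-BuLi (3 equiv), THF, −78 °C; then 21, −78 °C to rt; aq NH4Cl
Reagents that add atoms: (trimethylsilyl)diazomethane, C[Si](C)(C)C=[N+]=[N-]
Why: Colvin homologation: the lithiated diazo reagent adds to the C6 ketone, Peterson-type loss of silanolate and then nitrogen gives a diaryl alkylidene carbene, and a Fritsch–Buttenberg–Wiechell 1,2-aryl shift gives the diarylalkyne whichever aryl group migrates. One equivalent deprotonates the tertiary hydroxyl; the irreversible loss of nitrogen should draw material through the open keto form.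

Step 13
Reactants: 22 {3-({[tert-butyl(dimethyl)silyl]oxy}methyl)-2-{[4-(methoxymethoxy)phenyl]ethynyl}-6-[4-(methoxymethoxy)phenyl]phenyl}bis[4-(methoxymethoxy)phenyl]methanol
Product: 23 selaginellin, 4-{[3-(hydroxymethyl)-6-(4-hydroxyphenyl)-2-[(4-hydroxyphenyl)ethynyl]phenyl](4-hydroxyphenyl)methylidene}cyclohexa-2,5-dien-1-one
Conditions: 3 M aq HCl, MeOH–THF, rt to 40 °C; then aq NaHCO3
Reagents that add atoms: none
Why: Acid-catalysed acetal exchange removes the four aryl methoxymethyl groups and solvolyses the silyl ether. The carbinol ionises to a hydroxy-substituted triaryl cation, which loses a phenolic proton on neutralisation to give the quinone methide (fuchsone formation). This cation is too stabilised to attack the C2 aryl ring or the alkyne under dilute acid.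

## Compound list

1 | 4-hydroxybenzaldehyde | O=Cc1ccc(O)cc1 | starting material
2 | 4-(methoxymethoxy)benzaldehyde | COCOc1ccc(C=O)cc1 | intermediate
3 | 1-ethynyl-4-(methoxymethoxy)benzene | COCOc1ccc(C#C)cc1 | intermediate
4 | 1,3-dichloro-1,1,3,3-tetramethyldisiloxane | C[Si](C)(Cl)O[Si](C)(C)Cl | starting material
5 | lithium [4-(methoxymethoxy)phenyl]acetylide | COCOc1ccc(C#C[Li])cc1 | intermediate
6 | 1-chloro-3-{[4-(methoxymethoxy)phenyl]ethynyl}-1,1,3,3-tetramethyldisiloxane | COCOc1ccc(C#C[Si](C)(C)O[Si](C)(C)Cl)cc1 | intermediate
7 | tert-butyldimethyl(prop-2-yn-1-yloxy)silane | CC(C)(C)[Si](C)(C)OCC#C | starting material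
8 | lithium 3-[(tert-butyldimethylsilyl)oxy]prop-1-yn-1-ide | CC(C)(C)[Si](C)(C)OCC#C[Li] | intermediate
9 | 1-{3-[(tert-butyldimethylsilyl)oxy]prop-1-yn-1-yl}-3-{[4-(methoxymethoxy)phenyl]ethynyl}-1,1,3,3-tetramethyldisiloxane | COCOc1ccc(C#C[Si](C)(C)O[Si](C)(C)C#CCO[Si](C)(C)C(C)(C)C)cc1 | intermediate
10 | acetylene | C#C | starting material
11 | ethynylenedimagnesium dibromide | Br[Mg]C#C[Mg]Br | intermediate
12 | 1,4-bis[4-(methoxymethoxy)phenyl]but-2-yne-1,4-diol (meso and racemic mixture) | COCOc1ccc(cc1)C(O)C#CC(O)c1ccc(OCOC)cc1 | intermediate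
13 | 1,4-bis[4-(methoxymethoxy)phenyl]but-2-yne-1,4-dione | COCOc1ccc(cc1)C(=O)C#CC(=O)c1ccc(OCOC)cc1 | intermediate
14 | {7-({[tert-butyl(dimethyl)silyl]oxy}methyl)-4-[4-(methoxymethoxy)phenyl]-1,1,3,3-tetramethyl-1,3-dihydro-2,1,3-benzoxadisilole-5,6-diyl}bis{[4-(methoxymethoxy)phenyl]methanone} | CC(C)(C)[Si](C)(C)OCc1c2c(c(-c3ccc(OCOC)cc3)c(C(=O)c3ccc(OCOC)cc3)c1C(=O)c1ccc(OCOC)cc1)[Si](C)(C)O[Si]2(C)C | intermediate
15 | {3-(hydroxymethyl)-6-[4-(methoxymethoxy)phenyl]-1,2-phenylene}bis{[4-(methoxymethoxy)phenyl]methanone} | OCc1ccc(-c2ccc(OCOC)cc2)c(C(=O)c2ccc(OCOC)cc2)c1C(=O)c1ccc(OCOC)cc1 | intermediate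
16 | 7-[4-(methoxymethoxy)benzoyl]-1,6-bis[4-(methoxymethoxy)phenyl]-1,3-dihydro-2-benzofuran-1-ol (racemic) | OC1(c2ccc(OCOC)cc2)OCc2ccc(-c3ccc(OCOC)cc3)c(C(=O)c3ccc(OCOC)cc3)c12 | intermediate
17 | 4-bromophenol | Oc1ccc(Br)cc1 | starting material
18 | 1-bromo-4-(methoxymethoxy)benzene | COCOc1ccc(Br)cc1 | intermediate
19 | [4-(methoxymethoxy)phenyl]lithium | COCOc1ccc([Li])cc1 | intermediate
20 | 7-{hydroxybis[4-(methoxymethoxy)phenyl]methyl}-1,6-bis[4-(methoxymethoxy)phenyl]-1,3-dihydro-2-benzofuran-1-ol (racemic) | OC1(c2ccc(OCOC)cc2)OCc2ccc(-c3ccc(OCOC)cc3)c(C(O)(c3ccc(OCOC)cc3)c3ccc(OCOC)cc3)c12 | intermediate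
21 | {6-({[tert-butyl(dimethyl)silyl]oxy}methyl)-2-{hydroxybis[4-(methoxymethoxy)phenyl]methyl}-3-[4-(methoxymethoxy)phenyl]phenyl}[4-(methoxymethoxy)phenyl]methanone | CC(C)(C)[Si](C)(C)OCc1ccc(-c2ccc(OCOC)cc2)c(C(O)(c2ccc(OCOC)cc2)c2ccc(OCOC)cc2)c1C(=O)c1ccc(OCOC)cc1 | intermediate
22 | {3-({[tert-butyl(dimethyl)silyl]oxy}methyl)-2-{[4-(methoxymethoxy)phenyl]ethynyl}-6-[4-(methoxymethoxy)phenyl]phenyl}bis[4-(methoxymethoxy)phenyl]methanol | CC(C)(C)[Si](C)(C)OCc1ccc(-c2ccc(OCOC)cc2)c(C(O)(c2ccc(OCOC)cc2)c2ccc(OCOC)cc2)c1C#Cc1ccc(OCOC)cc1 | intermediate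
23 | selaginellin | O=C1C=CC(=C(c2ccc(O)cc2)c2c(-c3ccc(O)cc3)ccc(CO)c2C#Cc2ccc(O)cc2)C=C1 | target

## Step count and least certain steps

Total: 13 steps. Longest linear sequence: 10 steps (1, 2, 3, 4, 7, 8, 10, 11, 12, 13). The target has no stereocentre.

**Step 7 (key step).** The most likely failure is slow entry of the internal ynedione into a rhodacycle that carries an aryl and an oxymethyl group next to the metal. Oligomerisation of 9, trimerisation of 13 or conjugate addition of released PPh3 to 13 could then take over; the product is a hexasubstituted benzene, so the final reductive elimination is also crowded.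
The fallback drops the tether and builds ring A by cycloaddition and dehydrogenation; it sets out from 2 and 13 and comes back at 16.
- Aldehyde 2 is extended with triethyl 4-phosphonocrotonate (LiN(SiMe3)2, THF; Horner–Wadsworth–Emmons) to ethyl (2E,4E)-5-[4-(methoxymethoxy)phenyl]penta-2,4-dienoate F1.
- Reduction with i-Bu2AlH gives (2E,4E)-5-[4-(methoxymethoxy)phenyl]penta-2,4-dien-1-ol F2, and TBSCl with imidazole gives tert-butyl(dimethyl){[(2E,4E)-5-[4-(methoxymethoxy)phenyl]penta-2,4-dien-1-yl]oxy}silane F3.
- Thermal Diels–Alder addition of 13 in toluene should give racemic cis-{3-({[tert-butyl(dimethyl)silyl]oxy}methyl)-6-[4-(methoxymethoxy)phenyl]cyclohexa-1,4-diene-1,2-diyl}bis{[4-(methoxymethoxy)phenyl]methanone} F4.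
- DDQ dehydrogenates it to {3-({[tert-butyl(dimethyl)silyl]oxy}methyl)-6-[4-(methoxymethoxy)phenyl]-1,2-phenylene}bis{[4-(methoxymethoxy)phenyl]methanone} F5, and Bu4NF then removes the silyl ether to give 16. This path also removes the need for the carbon–silicon cleavage of step 8.

**Step 10.** The risk is loss of site selectivity: if the lithium hemiketalate opens to the keto alkoxide before the aryllithium has added at C1, addition at C6 competes, and the C1 carbonyl is itself shielded by two ortho substituents.
The fallback masks C6 covalently; it sets out from 16 and comes back at 20.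
- Methanol with catalytic pyridinium p-toluenesulfonate converts 16 into 7-[4-(methoxymethoxy)benzoyl]-1-methoxy-1,6-bis[4-(methoxymethoxy)phenyl]-1,3-dihydro-2-benzofuran F6.
- The organocerium reagent from 19 and CeCl3 (THF, −78 °C), which is less basic than 19 and so less prone to eliminate methanol from the ketal, adds to the C1 ketone to give {3-methoxy-3,5-bis[4-(methoxymethoxy)phenyl]-1,3-dihydro-2-benzofuran-4-yl}bis[4-(methoxymethoxy)phenyl]methanol F7.
- Aqueous acetic acid in THF hydrolyses the mixed ketal to 20.

**Step 12.** The neighbouring tertiary alkoxide may close onto the C6 carbonyl and keep the diazo anion out, and the ketone is flanked on both sides; addition could therefore stall before the irreversible loss of nitrogen.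
The fallback caps the tertiary oxygen before C6 is unmasked; it sets out from 16 and 19 and comes back at 23.
- After addition of 19 to 16 as in step 10, the cold dialkoxide is quenched with Me3SiCl. Mild aqueous work-up removes the labile silyl group from the hemiketal oxygen and should leave the hindered ether, 7-{bis[4-(methoxymethoxy)phenyl][(trimethylsilyl)oxy]methyl}-1,6-bis[4-(methoxymethoxy)phenyl]-1,3-dihydro-2-benzofuran-1-ol F8.
- TBSCl with imidazole gives {2-{bis[4-(methoxymethoxy)phenyl][(trimethylsilyl)oxy]methyl}-6-({[tert-butyl(dimethyl)silyl]oxy}methyl)-3-[4-(methoxymethoxy)phenyl]phenyl}[4-(methoxymethoxy)phenyl]methanone F9, which has no free hydroxyl.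
- The Colvin reagent then gives {[{3-({[tert-butyl(dimethyl)silyl]oxy}methyl)-2-{[4-(methoxymethoxy)phenyl]ethynyl}-6-[4-(methoxymethoxy)phenyl]phenyl}bis[4-(methoxymethoxy)phenyl]methyl]oxy}trimethylsilane F10, and the acid treatment of step 13 gives 23 directly.

**Step 13.** The risk is incomplete cleavage of the four aryl acetals under acid mild enough for the rest of the molecule. Stronger acid could induce closure of the triaryl cation onto the C2 aryl ring or addition of the C5 hydroxymethyl group to the alkyne.
The fallback replaces protic solvolysis by buffered silyl transfer and fluoride; it sets out from 22 and comes back at 23.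
- Me3SiOTf with 2,2′-bipyridyl in CH2Cl2 at 0 °C, then water, should convert the aryl acetals into phenols via their silyl ethers and ionise the carbinol, giving 4-{[3-({[tert-butyl(dimethyl)silyl]oxy}methyl)-6-(4-hydroxyphenyl)-2-[(4-hydroxyphenyl)ethynyl]phenyl](4-hydroxyphenyl)methylidene}cyclohexa-2,5-dien-1-one F11.
- HF·pyridine in THF then removes the silyl ether to give 23.

## Further compounds

F1 | step 7 | ethyl (2E,4E)-5-[4-(methoxymethoxy)phenyl]penta-2,4-dienoate | CCOC(=O)/C=C/C=C/c1ccc(OCOC)cc1
F2 | step 7 | (2E,4E)-5-[4-(methoxymethoxy)phenyl]penta-2,4-dien-1-ol | OC/C=C/C=C/c1ccc(OCOC)cc1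
F3 | step 7 | tert-butyl(dimethyl){[(2E,4E)-5-[4-(methoxymethoxy)phenyl]penta-2,4-dien-1-yl]oxy}silane | CC(C)(C)[Si](C)(C)OC/C=C/C=C/c1ccc(OCOC)cc1
F4 | step 7 | cis-{3-({[tert-butyl(dimethyl)silyl]oxy}methyl)-6-[4-(methoxymethoxy)phenyl]cyclohexa-1,4-diene-1,2-diyl}bis{[4-(methoxymethoxy)phenyl]methanone} (racemic, one enantiomer drawn) | CC(C)(C)[Si](C)(C)OC[C@@H]1C=C[C@H](c2ccc(OCOC)cc2)C(C(=O)c2ccc(OCOC)cc2)=C1C(=O)c1ccc(OCOC)cc1
F5 | step 7 | {3-({[tert-butyl(dimethyl)silyl]oxy}methyl)-6-[4-(methoxymethoxy)phenyl]-1,2-phenylene}bis{[4-(methoxymethoxy)phenyl]methanone} | CC(C)(C)[Si](C)(C)OCc1ccc(-c2ccc(OCOC)cc2)c(C(=O)c2ccc(OCOC)cc2)c1C(=O)c1ccc(OCOC)cc1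
F6 | step 10 | 7-[4-(methoxymethoxy)benzoyl]-1-methoxy-1,6-bis[4-(methoxymethoxy)phenyl]-1,3-dihydro-2-benzofuran (racemic) | COC1(c2ccc(OCOC)cc2)OCc2ccc(-c3ccc(OCOC)cc3)c(C(=O)c3ccc(OCOC)cc3)c12
F7 | step 10 | {3-methoxy-3,5-bis[4-(methoxymethoxy)phenyl]-1,3-dihydro-2-benzofuran-4-yl}bis[4-(methoxymethoxy)phenyl]methanol (racemic) | COC1(c2ccc(OCOC)cc2)OCc2ccc(-c3ccc(OCOC)cc3)c(C(O)(c3ccc(OCOC)cc3)c3ccc(OCOC)cc3)c12
F8 | step 12 | 7-{bis[4-(methoxymethoxy)phenyl][(trimethylsilyl)oxy]methyl}-1,6-bis[4-(methoxymethoxy)phenyl]-1,3-dihydro-2-benzofuran-1-ol (racemic) | OC1(c2ccc(OCOC)cc2)OCc2ccc(-c3ccc(OCOC)cc3)c(C(O[Si](C)(C)C)(c3ccc(OCOC)cc3)c3ccc(OCOC)cc3)c12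
F9 | step 12 | {2-{bis[4-(methoxymethoxy)phenyl][(trimethylsilyl)oxy]methyl}-6-({[tert-butyl(dimethyl)silyl]oxy}methyl)-3-[4-(methoxymethoxy)phenyl]phenyl}[4-(methoxymethoxy)phenyl]methanone | CC(C)(C)[Si](C)(C)OCc1ccc(-c2ccc(OCOC)cc2)c(C(O[Si](C)(C)C)(c2ccc(OCOC)cc2)c2ccc(OCOC)cc2)c1C(=O)c1ccc(OCOC)cc1
F10 | step 12 | {[{3-({[tert-butyl(dimethyl)silyl]oxy}methyl)-2-{[4-(methoxymethoxy)phenyl]ethynyl}-6-[4-(methoxymethoxy)phenyl]phenyl}bis[4-(methoxymethoxy)phenyl]methyl]oxy}trimethylsilane | CC(C)(C)[Si](C)(C)OCc1ccc(-c2ccc(OCOC)cc2)c(C(O[Si](C)(C)C)(c2ccc(OCOC)cc2)c2ccc(OCOC)cc2)c1C#Cc1ccc(OCOC)cc1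
F11 | step 13 | 4-{[3-({[tert-butyl(dimethyl)silyl]oxy}methyl)-6-(4-hydroxyphenyl)-2-[(4-hydroxyphenyl)ethynyl]phenyl](4-hydroxyphenyl)methylidene}cyclohexa-2,5-dien-1-one | CC(C)(C)[Si](C)(C)OCc1ccc(-c2ccc(O)cc2)c(C(c2ccc(O)cc2)=C2C=CC(=O)C=C2)c1C#Cc1ccc(O)cc1
A1 | alternative 1 | bis(4-methoxyphenyl){3-[(tert-butyldimethylsilyloxy)methyl]-2-[(4-methoxyphenyl)ethynyl]-6-(4-methoxyphenyl)phenyl}methanol | CC(C)(C)[Si](C)(C)OCc1ccc(-c2ccc(OC)cc2)c(C(O)(c2ccc(OC)cc2)c2ccc(OC)cc2)c1C#Cc1ccc(OC)cc1
A2 | alternative 1 | {6-{[(tert-butyldimethylsilyl)oxy]methyl}-2-[hydroxybis(4-methoxyphenyl)methyl]-3-(4-methoxyphenyl)phenyl}(4-methoxyphenyl)methanone | CC(C)(C)[Si](C)(C)OCc1ccc(-c2ccc(OC)cc2)c(C(O)(c2ccc(OC)cc2)c2ccc(OC)cc2)c1C(=O)c1ccc(OC)cc1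
A3 | alternative 2 | trans-2-[(benzyloxy)methyl]-6-(4-methoxybenzoyl)-5-(4-methoxyphenyl)cyclohex-2-en-1-one | O=C1C(COCc2ccccc2)=CC[C@H](c2ccc(OC)cc2)[C@H]1C(=O)c1ccc(OC)cc1
A4 | alternative 2 | 5-(benzyloxy)-1-(4-methoxyphenyl)pentane-1,3-dione | COc1ccc(cc1)C(=O)CC(=O)CCOCc1ccccc1
A5 | alternative 2 | (2E)-3-(4-methoxyphenyl)prop-2-enal | COc1ccc(/C=C/C=O)cc1
A6 | alternative 3 | 2-{3-chloro-2-(4-methoxybenzoyl)-6-[(methoxymethoxy)methyl]phenyl}-1-(4-methoxyphenyl)ethan-1-one | COCOCc1ccc(Cl)c(C(=O)c2ccc(OC)cc2)c1CC(=O)c1ccc(OC)cc1
A7 | alternative 3 | 3-chloro-6-[(methoxymethoxy)methyl]-2-(trimethylsilyl)phenyl trifluoromethanesulfonate | COCOCc1ccc(Cl)c([Si](C)(C)C)c1OS(=O)(=O)C(F)(F)F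
A8 | alternative 3 | 1,3-bis(4-methoxyphenyl)propane-1,3-dione | COc1ccc(cc1)C(=O)CC(=O)c1ccc(OC)cc1
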